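## Structural features

The target is an eleven-membered carbocycle of the humulane family, numbered here C1 (bearing the exocyclic methylene C12), C2=C3, C4 (gem-dimethyl), C5 (carbinol carbon), C6, C7, C8(CH3)=C9, C10 and C11; the C5 oxygen carries a 4-hydroxy-3-methoxybenzoyl group. Both ring alkenes are E: C2=C3 is conjugated with the exocyclic C1=C12 bond, and C8=C9 is an isolated trisubstituted alkene set off by the methylene pairs C6–C7 and C10–C11. C5, of R configuration, is the only stereocentre; it adjoins the quaternary C4 but no other stereogenic atom, so the task is one of absolute and not of relative configuration. The sensitive parts are the 1,3-diene (acid, palladium hydrides and electrophiles can move or consume it), the free phenol, and the aryl ester, which rules out strongly nucleophilic or reducing reagents once it is in place; the C5 oxygen is neopentyl-like and therefore slow to silylate, desilylate and acylate. The real difficulty is to close a medium ring holding five sp2 carbons with both ring alkenes E, and to make the trisubstituted alkene as a single geometric isomer. The key step draws on the array C7–C8(CH3)=C9(H)–C10–C11: a methyl group and a two-carbon chain cis to each other on neighbouring alkene carbons is what syn addition of methyl and a two-carbon electrophile to a terminal C8≡C9 alkyne leaves behind. For the atom bookkeeping of that step, the alkyne partner holds C2 to C9 (its vinyl group is C3=C2) and the homoallylic alcohol formed from it holds C2 to C11, so that only C1 and C12 remain to be added.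

## Logic of the disconnections

24 ⇒ 23. The phenolic O–H is exchanged for an aryl O–acetyl bond. The reason is chemoselectivity: a free phenol would compete with the hindered C5 hydroxyl for the activated acid. The skeleton is not simplified, but ester formation becomes unambiguous. The forward step must cleave an aryl acetate and leave the C5 aroyl ester alone.

23 ⇒ 19 + 21. The acyl C–O bond between the C5 oxygen and the aroyl carbonyl is cut. This is the only heteroatom link between the aromatic and the terpenoid part, and cutting it keeps the base-labile ester out of all organometallic steps. The gain is convergence (a C15 alcohol and an aromatic acid). The forward step must acylate a hydroxyl flanked by a quaternary carbon, which calls for the highly activated donor 22 and nucleophilic catalysis; acylation at oxygen leaves C5 untouched.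

21 ⇒ 20. The aryl O–acetyl bond is cut to reveal the commercial acid. One step; the only demand is that any acylation at the carboxyl group be reversed on aqueous work-up.

19 ⇒ 18. The O–Si bond at C5 is cut. The hydroxyl has to be masked through the aluminium, lithium and palladium chemistry. The forward step needs fluoride to reach a hindered silyl ether without harming the diene.

18 ⇒ 17. The C1–C2 ring bond is cut. It is an sp2–sp2 bond of the diene, and cutting it opens the ring to a chain with a monosubstituted alkene on the quaternary C4 at one end and a 2-bromoalkene at the other. The medium ring and the diene vanish together. The forward step demands that an 11-endo carbopalladation outrun intermolecular coupling and that β-hydride elimination give E-C2=C3; C4, having no hydrogen, leaves no other direction of elimination.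

17 ⇒ 15. The C1–Br bond (with the C12–H bond made alongside) is cut, leading back through 16 to a terminal alkyne. A terminal alkyne is the simplest and most robust precursor of a 2-haloalkene. The forward step must place the metal on the internal carbon C1 and ignore the vinyl group, the trisubstituted alkene and the silyl ether, which a protic acid would not.

15 ⇒ 13. The C11–C1 single bond is cut (through 14). C1 and C12 then come from a two-carbon acetylide. The demand is that substitution at a homoallylic primary iodide beat elimination toward a conjugated diene.

13 ⇒ 12. The C11–I bond is traced back to the C11–O bond. This is a functional-group change that hands the key-step product on as an electrophile; it must be neutral enough for the silyl ether.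

12 ⇒ 7 + 8 + 9. Two bonds are cut at once, C8–CH3 and C9–C10 (through 10 and 11). This removes the trisubstituted alkene, its geometry problem and three carbons in a single operation and leaves a terminal alkyne. The forward step demands syn addition with methyl on C8 and metal on C9, transfer of the alkenyl group (not methyl or butyl) to 9, and indifference toward the vinyl group and the silyl ether.

7 ⇒ 6. The O–Si bond is cut. The free hydroxyl would consume the aluminium reagent and complicate ate formation. The demand is silylation of a neopentyl-like secondary alcohol, hence a silyl triflate.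

6 ⇒ 2 + 3. The C4–C5 bond is cut (through 4 and 5). This bond joins the quaternary carbon to the stereocentre, so one step creates both; the fragments are five-carbon pieces of no stereochemical content. The forward step must join the CMe2 terminus (not the CH2 terminus) of the allyl unit to the aldehyde and control the face of attack by the chiral boron ligands.

2 ⇒ 1. Only the oxidation level changes. The demand is a mild oxidation and careful handling of a volatile aldehyde.

## Other disconnections considered

Alternative 1: The cut is the C7–C8 single bond. In the forward direction an open-chain E-alkenyl iodide bearing a 1-substituted cyclopropanol made of C5, C6 and C7 (A2) would be treated with Pd(OAc)2, a bulky phosphine and Cs2CO3. Zerovalent palladium inserts into the C8–I bond, the palladium cyclopropanolate undergoes β-carbon elimination to a C7 homoenolate, and reductive elimination joins C7 to C8, closing the ring as the achiral trienone A1. Enantioselective reduction of the C5 ketone would then lead to 19.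
- In favour: release of cyclopropane strain makes the closure irreversible; the sp3–sp2 bond forms with retention of an alkene geometry fixed beforehand; no palladium hydride arises in the productive cycle.
- Against: the homoenolate can lose a β-hydrogen from C6 and give an open-chain enone; the diene C12=C1–C2=C3 must already be present in A2 and is itself a partner for alkenylpalladium; the cyclopropanol must be made from an ester at a neopentyl position; C5 would be set last, by reagent-controlled reduction of a hindered ketone in a mobile ring.
- Comparison: on structure the plans are equals for C8=C9, since the iodide of A2 would itself come from a zirconium-catalysed methylalumination quenched with iodine. On mechanism the alternative is the better on diene integrity during ring closure and on access to either enantiomer from the achiral A1. The chosen plan is the better on stereocontrol, because C5 is fixed early by a reagent of established facial preference. On step economy the two should be about equal: the alternative saves the C5 protecting group but spends steps on the acyclic diene and the final reduction.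

Alternative 2: The cut is the C2=C3 double bond. In the forward direction the open-chain precursor A4, with a non-enolisable aldehyde at C3 and a β-ketophosphonate spanning C1 and C2, would be cyclised with LiCl and DBU at high dilution (Horner–Wadsworth–Emmons) to the dienone A3. Methylenation of the C1 ketone would then give 18.
- In favour: this olefination is among the best-proven macrocyclisations, irreversible and E-selective; the aldehyde on C4 can neither enolise nor epimerise; C5 and C8=C9 could be made exactly as in the chosen plan.
- Against: C3 must travel through the chain assembly as a masked aldehyde, which a plain vinyl group cannot supply once the more electron-rich C8=C9 alkene is present; the ketophosphonate costs a further carbon–carbon bond formation; the exocyclic methylene must be installed afterwards on an enolisable ring enone.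
- Comparison: on structure the plans are equal, both closing the ring in the C1–C3 region beside the quaternary carbon. On mechanism the alternative is the better in precedent for E-selective ring closure, and it avoids palladium hydride altogether. On step economy the chosen plan is shorter by roughly the masking and unmasking of C3, the phosphonate installation and the methylenation.

Alternative 3: The cut is the C1–C2 bond, the same bond that step 8 of the chosen plan closes. In the forward direction the methyl ketone A7 would be converted by kinetic enolisation into the terminal enol triflate A6. Pd(OAc)2, PPh3 and an amine base at high dilution would then bring about oxidative addition of zerovalent palladium, carbopalladation at the terminal vinyl carbon C2 and β-hydride elimination to A5, which is the same compound as 18.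
- In favour: oxidative addition into a triflate is fast and gives a cationic alkenylpalladium with a free coordination site without any silver additive; the quaternary C4 dictates the regiochemistry of insertion and the direction of β-hydride elimination.
- Against: A7 has two enolisable flanks, so the regiochemistry of triflation is a selectivity to be won; terminal enol triflates are prone to hydrolysis and to elimination to the alkyne under base; A7 itself needs a hydration of 15 or an acyl-anion alkylation of 13.
- Comparison: on structure and on the ring-forming mechanism the alternative and the chosen plan are equals, because the chosen plan uses the bromide analogue of the same event. The triflate is the better on halide-free, silver-free cationic conditions. The bromide is the better on step economy (one step from 15 instead of two) and on regiochemical certainty. The alternative leaves the origin of the E-trisubstituted alkene open, which is why the strategic weight is placed on step 4.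

Key step: step 4

Remarks on the chemistry:

- Assumption: the prenylborane with isopinocampheyl (Ipc) groups derived from (+)-α-pinene is taken to attack the Si face of the aldehyde, as the parent B-allyl reagent does; this face corresponds to R at C5. Should the sense prove opposite, the borane from (−)-α-pinene would be used with nothing else changed.
- Addition of free hydrogen bromide to the terminal alkyne is avoided: it would also attack the trisubstituted alkene and the silyl ether. The 2-bromoalkene is made by hydrometalation and bromination instead.
- Compound 21 is also an article of commerce; if it is bought, step 10 falls away.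

Step 1

Reactants: 1 pent-4-yn-1-ol

Product: 2 pent-4-ynal

Conditions: (COCl)2, DMSO, CH2Cl2, −78 °C; Et3N, −78 → 0 °C; used as a cold solution

Reagents that add atoms: none

Why: Swern oxidation (activated dimethyl sulfoxide) stops at the aldehyde and leaves the terminal alkyne alone; the volatile aldehyde is carried on in solution to avoid loss and self-condensation.

Step 2

Reactants: 2 pent-4-ynal; 3 3-methylbuta-1,2-diene

Product: 6 (4R)-3,3-dimethyloct-1-en-7-yn-4-ol, via prenylborane 4 (not isolated), via borinate 5 (not isolated)

Conditions: (−)-Ipc2BH [from (+)-α-pinene], 3, THF, −25 °C; 2, Et2O, −78 °C; aq. NaOH, H2O2, 0 °C → rt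

Reagents that add atoms: none

Why: Hydroboration of the unsubstituted terminus of the allene gives the γ,γ-dimethylallylborane 4, which adds to the aldehyde through a closed chair six-membered transition state with allylic transposition, so the C4–C5 bond forms at the CMe2 terminus (Brown asymmetric allylboration, reverse prenylation). The isopinocampheyl groups should steer attack to the Si face of the aldehyde, which sets R at C5; oxidative work-up cleaves borinate 5.

Step 3

Reactants: 6 (4R)-3,3-dimethyloct-1-en-7-yn-4-ol

Product: 7 tert-butyl{[(4R)-3,3-dimethyloct-1-en-7-yn-4-yl]oxy}dimethylsilane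

Conditions: TBSOTf, 2,6-lutidine, CH2Cl2, 0 °C

Reagents that add atoms: tert-butyldimethylsilyl trifluoromethanesulfonate, `CC(C)(C)[Si](C)(C)OS(=O)(=O)C(F)(F)F`

Why: O-silylation; the triflate is needed because the neopentyl-like secondary hydroxyl is too hindered for the silyl chloride. The ether is stable to the aluminium, lithium, nickel and palladium reagents that follow and is still cleavable by fluoride.

Step 4

Reactants: 7 tert-butyl{[(4R)-3,3-dimethyloct-1-en-7-yn-4-yl]oxy}dimethylsilane; 8 trimethylaluminium; 9 oxirane

Product: 12 (3E,7R)-7-[(tert-butyldimethylsilyl)oxy]-4,8,8-trimethyldeca-3,9-dien-1-ol, via alkenylalane 10 (not isolated), via lithium alanate 11 (not isolated)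

Conditions: Al(CH3)3 (2.5 equiv), Cp2ZrCl2 (0.25 equiv), CH2Cl2, 0 °C → rt; volatiles removed in vacuo; hexane, n-BuLi (1.0 equiv), 0 °C; oxirane (3 equiv), THF, −30 °C → rt; aq. KNaC4H4O6 (tartrate)

Reagents that add atoms: trimethylaluminium 8, `C[Al](C)C`; oxirane 9, `C1CO1`

Why: Al(CH3)3 and Cp2ZrCl2 form a methylzirconium–aluminium species that adds CH3 and metal syn across the terminal C8≡C9 bond, methyl going to the internal carbon C8 and metal to the terminal carbon C9, and transmetalation leaves the E-alkenylalane 10 (zirconium-catalysed methylalumination, Negishi carboalumination). n-BuLi turns 10 into the more nucleophilic four-coordinate alanate 11, whose alkenyl group is transferred in preference to methyl or butyl to a carbon of oxirane with retention of alkene geometry, so the C9–C10 bond and the C11 alkoxide arise in the same flask; this is the established alkenylalanate–epoxide route to E-homoallylic alcohols. No ring closes and no stereocentre is formed; C5 is remote from the reacting atoms and is not at risk. The step needs regiocontrol at the alkyne, syn addition, and preference for the alkyne over the vinyl group: the first two are inherent to carbometalation of a monosubstituted alkyne, and the vinyl group on the quaternary C4 is too hindered and unactivated to react. The silyl ether is not cleaved by the aluminium reagents, and removing surplus Al(CH3)3 before adding n-BuLi keeps methylalanates from consuming oxirane.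

Step 5

Reactants: 12 (3E,7R)-7-[(tert-butyldimethylsilyl)oxy]-4,8,8-trimethyldeca-3,9-dien-1-ol

Product: 13 tert-butyl{[(4R,7E)-10-iodo-3,3,7-trimethyldeca-1,7-dien-4-yl]oxy}dimethylsilane

Conditions: I2, PPh3, imidazole, CH2Cl2, 0 °C → rt

Reagents that add atoms: iodine, `II`

Why: Appel-type iodination: the primary alkoxyphosphonium ion is displaced by iodide in an SN2 step; the imidazole-buffered medium spares the silyl ether and the alkenes.

Step 6

Reactants: 13 tert-butyl{[(4R,7E)-10-iodo-3,3,7-trimethyldeca-1,7-dien-4-yl]oxy}dimethylsilane

Product: 15 tert-butyldimethyl{[(4R,7E)-3,3,7-trimethyldodeca-1,7-dien-11-yn-4-yl]oxy}silane, via silylalkyne 14 (not isolated)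

Conditions: HC≡CSiMe3, n-BuLi, THF, −78 °C; 13, DMPU, −78 °C → rt; then MeOH, K2CO3 (0.2 equiv), rt

Reagents that add atoms: ethynyltrimethylsilane, `C#C[Si](C)(C)C`

Why: SN2 alkylation of a lithium acetylide by a primary iodide in a dipolar medium, which should outpace elimination; the C-silyl cap prevents proton shuffling and double alkylation. It is removed by base-catalysed methanolysis in the same flask, conditions the hindered C5 silyl ether withstands.

Step 7

Reactants: 15 tert-butyldimethyl{[(4R,7E)-3,3,7-trimethyldodeca-1,7-dien-11-yn-4-yl]oxy}silane

Product: 17 {[(4R,7E)-11-bromo-3,3,7-trimethyldodeca-1,7,11-trien-4-yl]oxy}(tert-butyl)dimethylsilane, via alkenylaluminium 16 (not isolated)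

Conditions: i-Bu2AlH (1.3 equiv), NiCl2[Ph2P(CH2)3PPh2] (3 mol%), THF, 0 °C → rt; NBS (1.4 equiv), 0 °C

Reagents that add atoms: N-bromosuccinimide, `O=C1CCC(=O)N1Br`

Why: Nickel-catalysed α-selective hydroalumination: the bisphosphine nickel hydride puts hydrogen on the terminal carbon and aluminium on the internal carbon C1, and N-bromosuccinimide replaces the C–Al bond by C–Br. The non-acidic sequence leaves the trisubstituted alkene, the hindered vinyl group and the silyl ether alone.

Step 8

Reactants: 17 {[(4R,7E)-11-bromo-3,3,7-trimethyldodeca-1,7,11-trien-4-yl]oxy}(tert-butyl)dimethylsilane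

Product: 18 tert-butyldimethyl{[(1R,3E,8E)-2,2,9-trimethyl-5-methylidenecycloundeca-3,8-dien-1-yl]oxy}silane

Conditions: Pd(OAc)2 (20 mol%), PPh3 (60 mol%), Ag2CO3 (1.5 equiv), MeCN, 80 °C, slow addition of 17 to 1 mM

Reagents that add atoms: none

Why: Intramolecular Mizoroki–Heck macrocyclisation: zerovalent palladium inserts into the C1–Br bond, the alkenylpalladium adds syn to the vinyl group with C1 bonding to the terminal carbon C2 (11-endo), and syn β-hydride elimination, possible only toward C2 because C4 has no hydrogen, should give E-C2=C3 in conjugation with C1=C12. Ag2CO3 removes bromide and the palladium hydride so that the diene is not isomerised; high dilution suppresses oligomerisation, and the C8=C9 alkene could only be reached through a four- or five-membered ring and stays out.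

Step 9

Reactants: 18 tert-butyldimethyl{[(1R,3E,8E)-2,2,9-trimethyl-5-methylidenecycloundeca-3,8-dien-1-yl]oxy}silane

Product: 19 (1R,3E,8E)-2,2,9-trimethyl-5-methylidenecycloundeca-3,8-dien-1-ol

Conditions: n-Bu4NF, THF, 50 °C

Reagents that add atoms: none

Why: Fluoride-induced Si–O cleavage driven by the Si–F bond; warming compensates for hindrance at C5, and the basic, non-acidic medium leaves the diene in place.

Step 10

Reactants: 20 vanillic acid (4-hydroxy-3-methoxybenzoic acid)

Product: 21 4-acetoxy-3-methoxybenzoic acid

Conditions: Ac2O, pyridine, rt; then H2O

Reagents that add atoms: acetic anhydride, `CC(=O)OC(C)=O`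

Why: O-acetylation of the phenol; any mixed anhydride formed at the carboxyl group is hydrolysed on aqueous work-up. Acetyl is chosen because it can later be removed by mild aminolysis without touching a benzoate ester.

Step 11

Reactants: 19 (1R,3E,8E)-2,2,9-trimethyl-5-methylidenecycloundeca-3,8-dien-1-ol; 21 4-acetoxy-3-methoxybenzoic acid

Product: 23 (1R,3E,8E)-2,2,9-trimethyl-5-methylidenecycloundeca-3,8-dien-1-yl 4-acetoxy-3-methoxybenzoate, via acid chloride 22 (not isolated)

Conditions: 21, (COCl)2, DMF (cat.), CH2Cl2, 0 °C → rt, evaporate; 19, Et3N, DMAP (1 equiv), CH2Cl2, rt → 40 °C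

Reagents that add atoms: none

Why: Acid chloride formation followed by DMAP-catalysed acylation through an N-acylpyridinium ion, which is reactive enough for a hydroxyl next to a quaternary carbon. The C5–O bond is not broken, so the configuration is retained.

Step 12

Reactants: 23 (1R,3E,8E)-2,2,9-trimethyl-5-methylidenecycloundeca-3,8-dien-1-yl 4-acetoxy-3-methoxybenzoate

Product: 24 (1R,3E,8E)-2,2,9-trimethyl-5-methylidenecycloundeca-3,8-dien-1-yl 4-hydroxy-3-methoxybenzoate (target)

Conditions: pyrrolidine (2 equiv), CH2Cl2, 0 °C → rt

Reagents that add atoms: none

Why: Chemoselective aminolysis: the aryl acetate is a far better acyl donor than the hindered, electron-rich alkyl benzoate, so only the acetyl group is removed and the phenol is released without acid or strong base near the diene.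

Compound list

```
1 | pent-4-yn-1-ol | C#CCCCO | starting material
2 | pent-4-ynal | C#CCCC=O | intermediate
3 | 3-methylbuta-1,2-diene | CC(C)=C=C | starting material
4 | (3-methylbut-2-en-1-yl)bis[(1R,2S,3R,5R)-2,6,6-trimethylbicyclo[3.1.1]heptan-3-yl]borane | CC(C)=CCB([C@@H]1C[C@@H]2C[C@H]([C@H]1C)C2(C)C)[C@@H]1C[C@@H]2C[C@H]([C@H]1C)C2(C)C | intermediate
5 | (4R)-3,3-dimethyloct-1-en-7-yn-4-yl bis[(1R,2S,3R,5R)-2,6,6-trimethylbicyclo[3.1.1]heptan-3-yl]borinate | C=CC(C)(C)[C@H](OB([C@@H]1C[C@@H]2C[C@H]([C@H]1C)C2(C)C)[C@@H]1C[C@@H]2C[C@H]([C@H]1C)C2(C)C)CCC#C | intermediate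
6 | (4R)-3,3-dimethyloct-1-en-7-yn-4-ol | C=CC(C)(C)[C@H](O)CCC#C | intermediate
7 | tert-butyl{[(4R)-3,3-dimethyloct-1-en-7-yn-4-yl]oxy}dimethylsilane | C=CC(C)(C)[C@H](O[Si](C)(C)C(C)(C)C)CCC#C | intermediate
8 | trimethylaluminium | C[Al](C)C | starting material
9 | oxirane | C1CO1 | starting material
10 | [(1E,5R)-5-[(tert-butyldimethylsilyl)oxy]-2,6,6-trimethylocta-1,7-dien-1-yl]dimethylalane | C=CC(C)(C)[C@H](O[Si](C)(C)C(C)(C)C)CC/C(C)=C/[Al](C)C | intermediate
11 | lithium butyl[(1E,5R)-5-[(tert-butyldimethylsilyl)oxy]-2,6,6-trimethylocta-1,7-dien-1-yl]dimethylaluminate | [Li+].C=CC(C)(C)[C@H](O[Si](C)(C)C(C)(C)C)CC/C(C)=C/[Al-](C)(C)CCCC | intermediate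
12 | (3E,7R)-7-[(tert-butyldimethylsilyl)oxy]-4,8,8-trimethyldeca-3,9-dien-1-ol | C=CC(C)(C)[C@H](O[Si](C)(C)C(C)(C)C)CC/C(C)=C/CCO | intermediate
13 | tert-butyl{[(4R,7E)-10-iodo-3,3,7-trimethyldeca-1,7-dien-4-yl]oxy}dimethylsilane | C=CC(C)(C)[C@H](O[Si](C)(C)C(C)(C)C)CC/C(C)=C/CCI | intermediate
14 | tert-butyldimethyl{[(4R,7E)-3,3,7-trimethyl-12-(trimethylsilyl)dodeca-1,7-dien-11-yn-4-yl]oxy}silane | C=CC(C)(C)[C@H](O[Si](C)(C)C(C)(C)C)CC/C(C)=C/CCC#C[Si](C)(C)C | intermediate
15 | tert-butyldimethyl{[(4R,7E)-3,3,7-trimethyldodeca-1,7-dien-11-yn-4-yl]oxy}silane | C=CC(C)(C)[C@H](O[Si](C)(C)C(C)(C)C)CC/C(C)=C/CCC#C | intermediate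
16 | [(5E,9R)-9-[(tert-butyldimethylsilyl)oxy]-6,10,10-trimethyldodeca-1,5,11-trien-2-yl]bis(2-methylpropyl)alane | C=CC(C)(C)[C@H](O[Si](C)(C)C(C)(C)C)CC/C(C)=C/CCC(=C)[Al](CC(C)C)CC(C)C | intermediate
17 | {[(4R,7E)-11-bromo-3,3,7-trimethyldodeca-1,7,11-trien-4-yl]oxy}(tert-butyl)dimethylsilane | C=CC(C)(C)[C@H](O[Si](C)(C)C(C)(C)C)CC/C(C)=C/CCC(Br)=C | intermediate
18 | tert-butyldimethyl{[(1R,3E,8E)-2,2,9-trimethyl-5-methylidenecycloundeca-3,8-dien-1-yl]oxy}silane | C=C1/C=C/C(C)(C)[C@H](O[Si](C)(C)C(C)(C)C)CC/C(C)=C/CC1 | intermediate
19 | (1R,3E,8E)-2,2,9-trimethyl-5-methylidenecycloundeca-3,8-dien-1-ol | C=C1/C=C/C(C)(C)[C@H](O)CC/C(C)=C/CC1 | intermediate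
20 | vanillic acid (4-hydroxy-3-methoxybenzoic acid) | COc1cc(C(=O)O)ccc1O | starting material
21 | 4-acetoxy-3-methoxybenzoic acid | COc1cc(C(=O)O)ccc1OC(C)=O | intermediate
22 | 4-acetoxy-3-methoxybenzoyl chloride | COc1cc(C(Cl)=O)ccc1OC(C)=O | intermediate
23 | (1R,3E,8E)-2,2,9-trimethyl-5-methylidenecycloundeca-3,8-dien-1-yl 4-acetoxy-3-methoxybenzoate | C=C1/C=C/C(C)(C)[C@H](OC(=O)c2ccc(OC(C)=O)c(OC)c2)CC/C(C)=C/CC1 | intermediate
24 | (1R,3E,8E)-2,2,9-trimethyl-5-methylidenecycloundeca-3,8-dien-1-yl 4-hydroxy-3-methoxybenzoate | C=C1/C=C/C(C)(C)[C@H](OC(=O)c2ccc(O)c(OC)c2)CC/C(C)=C/CC1 | target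
```

Total step count: 12. Longest linear sequence: 11 steps (1 to 24 through steps 1–9, 11 and 12); step 10 is a one-step side branch.

Least certain steps

Step 4 (key step). The most likely failure is incomplete formation of the ate complex or sluggish attack on oxirane, so that work-up protonates the alkenyl–aluminium bond and returns the methylated alkene without the two-carbon unit. Transfer of methyl or butyl instead of the alkenyl group, and consumption of oxirane by residual Al(CH3)3, act in the same direction. Fallback, setting out from 7 by way of 10 and coming back at 12: alkenylalane 10 is quenched with iodine to tert-butyl{[(4R,7E)-8-iodo-3,3,7-trimethylocta-1,7-dien-4-yl]oxy}dimethylsilane F1. Iodine–lithium exchange (t-BuLi, Et2O, −78 °C) gives [(1E,5R)-5-[(tert-butyldimethylsilyl)oxy]-2,6,6-trimethylocta-1,7-dien-1-yl]lithium F2, which opens oxirane 9 (with BF3·OEt2 if needed) with retention of geometry to give 12. The same two bonds are made, but through a harder nucleophile in two operations.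

Step 8. The most likely failure is intermolecular Heck coupling (oligomerisation) winning over closure of the strained eleven-membered ring; a second risk is migration of the diene through re-addition of palladium hydride. Fallback, setting out from 17 and coming back at 18, closes the same C1–C2 bond by carbonyl addition instead of carbopalladation. Hydroboration of the monosubstituted vinyl group (9-BBN, THF; NaOH, H2O2; the bromoalkene is deactivated toward the borane) should give (4R,7E)-11-bromo-4-[(tert-butyldimethylsilyl)oxy]-3,3,7-trimethyldodeca-7,11-dien-1-ol F3. Oxidation (Dess–Martin periodinane) gives (4R,7E)-11-bromo-4-[(tert-butyldimethylsilyl)oxy]-3,3,7-trimethyldodeca-7,11-dienal F4. Nozaki–Hiyama–Kishi macrocyclisation (CrCl2, NiCl2 cat., DMSO/THF, high dilution) gives (5E,9R)-9-[(tert-butyldimethylsilyl)oxy]-6,10,10-trimethyl-2-methylidenecycloundec-5-en-1-ol F5 as a mixture of carbinol epimers, which is of no consequence. Dehydration with Martin sulfurane, possible only toward C3 because C1 bears no hydrogen, should then give 18.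

Step 7. The most likely failures are erosion of regioselectivity in the hydroalumination (aluminium at the terminal carbon, leading to the 1-bromoalkene), deprotonation of the terminal alkyne by the hydride, or bromination of the electron-rich trisubstituted alkene by surplus N-bromosuccinimide. Fallback, setting out from 15 and coming back at 17, uses haloboration instead of hydrometalation: B-bromo-9-borabicyclo[3.3.1]nonane (CH2Cl2, 0 °C) adds B–Br syn across the alkyne with bromine on the internal carbon to give 9-[(1Z,5E,9R)-2-bromo-9-[(tert-butyldimethylsilyl)oxy]-6,10,10-trimethyldodeca-1,5,11-trien-1-yl]-9-borabicyclo[3.3.1]nonane F6, and protodeboronation with acetic acid gives 17.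

Step 2. The most likely failures are insufficient facial selectivity with this small, unbranched aldehyde, loss of the volatile aldehyde before it reacts, and difficult separation from the terpene alcohol released on work-up. Fallback, setting out from 2 and coming back at 6, sets C5 by catalyst-controlled reduction instead of allylboration. Indium-mediated Barbier prenylation (1-bromo-3-methylbut-2-ene, indium powder, THF/H2O), which also bonds through the CMe2 terminus, gives racemic 3,3-dimethyloct-1-en-7-yn-4-ol F7. Oxidation (Dess–Martin periodinane) gives 3,3-dimethyloct-1-en-7-yn-4-one F8. Corey–Bakshi–Shibata reduction with the (S)-oxazaborolidine and catecholborane (toluene, −78 °C; tert-alkyl against primary alkyl is the favourable case, and catecholborane at this temperature spares alkyne and alkene) should give 6.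

Step 11. The most likely failure is slow acylation at the hindered hydroxyl, which gives time for acetyl transfer from the aryl acetate to the alcohol or for decomposition of the acid chloride. Fallback, setting out from 19 and 20 and coming back at 24, uses a non-transferable phenol protecting group and a pre-formed alkoxide. Vanillic acid 20 is converted (TBSCl, imidazole, DMF; then K2CO3, aq. MeOH) into 4-[(tert-butyldimethylsilyl)oxy]-3-methoxybenzoic acid F9 and then ((COCl)2, DMF cat.) into 4-[(tert-butyldimethylsilyl)oxy]-3-methoxybenzoyl chloride F10. Alcohol 19 is deprotonated (n-BuLi, THF, −78 °C) to lithium (1R,3E,8E)-2,2,9-trimethyl-5-methylidenecycloundeca-3,8-dien-1-olate F11, which is acylated by F10 to (1R,3E,8E)-2,2,9-trimethyl-5-methylidenecycloundeca-3,8-dien-1-yl 4-[(tert-butyldimethylsilyl)oxy]-3-methoxybenzoate F12. Buffered fluoride (n-Bu4NF, AcOH, THF, 0 °C) then frees the phenol to give 24.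

## Further compounds

```
F1 | step 4 | tert-butyl{[(4R,7E)-8-iodo-3,3,7-trimethylocta-1,7-dien-4-yl]oxy}dimethylsilane | C=CC(C)(C)[C@H](O[Si](C)(C)C(C)(C)C)CC/C(C)=C/I
F2 | step 4 | [(1E,5R)-5-[(tert-butyldimethylsilyl)oxy]-2,6,6-trimethylocta-1,7-dien-1-yl]lithium | C=CC(C)(C)[C@H](O[Si](C)(C)C(C)(C)C)CC/C(C)=C/[Li]
F3 | step 8 | (4R,7E)-11-bromo-4-[(tert-butyldimethylsilyl)oxy]-3,3,7-trimethyldodeca-7,11-dien-1-ol | OCCC(C)(C)[C@H](O[Si](C)(C)C(C)(C)C)CC/C(C)=C/CCC(Br)=C
F4 | step 8 | (4R,7E)-11-bromo-4-[(tert-butyldimethylsilyl)oxy]-3,3,7-trimethyldodeca-7,11-dienal | O=CCC(C)(C)[C@H](O[Si](C)(C)C(C)(C)C)CC/C(C)=C/CCC(Br)=C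
F5 | step 8 | (5E,9R)-9-[(tert-butyldimethylsilyl)oxy]-6,10,10-trimethyl-2-methylidenecycloundec-5-en-1-ol (carbinol epimers) | C=C1C(O)CC(C)(C)[C@H](O[Si](C)(C)C(C)(C)C)CC/C(C)=C/CC1
F6 | step 7 | 9-[(1Z,5E,9R)-2-bromo-9-[(tert-butyldimethylsilyl)oxy]-6,10,10-trimethyldodeca-1,5,11-trien-1-yl]-9-borabicyclo[3.3.1]nonane | C=CC(C)(C)[C@H](O[Si](C)(C)C(C)(C)C)CC/C(C)=C/CC/C(Br)=C/B1C2CCCC1CCC2
F7 | step 2 | rac-3,3-dimethyloct-1-en-7-yn-4-ol | C=CC(C)(C)C(O)CCC#C
F8 | step 2 | 3,3-dimethyloct-1-en-7-yn-4-one | C=CC(C)(C)C(=O)CCC#C
F9 | step 11 | 4-[(tert-butyldimethylsilyl)oxy]-3-methoxybenzoic acid | COc1cc(C(=O)O)ccc1O[Si](C)(C)C(C)(C)C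
F10 | step 11 | 4-[(tert-butyldimethylsilyl)oxy]-3-methoxybenzoyl chloride | COc1cc(C(Cl)=O)ccc1O[Si](C)(C)C(C)(C)C
F11 | step 11 | lithium (1R,3E,8E)-2,2,9-trimethyl-5-methylidenecycloundeca-3,8-dien-1-olate | C=C1/C=C/C(C)(C)[C@H]([O-])CC/C(C)=C/CC1.[Li+]
F12 | step 11 | (1R,3E,8E)-2,2,9-trimethyl-5-methylidenecycloundeca-3,8-dien-1-yl 4-[(tert-butyldimethylsilyl)oxy]-3-methoxybenzoate | C=C1/C=C/C(C)(C)[C@H](OC(=O)c2ccc(O[Si](C)(C)C(C)(C)C)c(OC)c2)CC/C(C)=C/CC1
A1 | alternative 1 | (3E,8E)-2,2,9-trimethyl-5-methylidenecycloundeca-3,8-dien-1-one | C=C1/C=C/C(C)(C)C(=O)CC/C(C)=C/CC1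
A2 | alternative 1 | 1-[(3E,8E)-9-iodo-2-methyl-5-methylidenedeca-3,8-dien-2-yl]cyclopropan-1-ol | OC1(CC1)C(C)(C)/C=C/C(=C)CC/C=C(\C)I
A3 | alternative 2 | (2E,5R,8E)-5-[(tert-butyldimethylsilyl)oxy]-4,4,8-trimethylcycloundeca-2,8-dien-1-one | O=C1/C=C/C(C)(C)[C@H](O[Si](C)(C)C(C)(C)C)CC/C(C)=C/CC1
A4 | alternative 2 | dimethyl [(5E,9R)-9-[(tert-butyldimethylsilyl)oxy]-6,10,10-trimethyl-2,11-dioxoundec-5-en-1-yl]phosphonate | O=CC(C)(C)[C@H](O[Si](C)(C)C(C)(C)C)CC/C(C)=C/CCC(=O)CP(=O)(OC)OC
A5 | alternative 3 | tert-butyldimethyl{[(1R,3E,8E)-2,2,9-trimethyl-5-methylidenecycloundeca-3,8-dien-1-yl]oxy}silane (identical with 18) | C=C1/C=C/C(C)(C)[C@H](O[Si](C)(C)C(C)(C)C)CC/C(C)=C/CC1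
A6 | alternative 3 | (5E,9R)-9-[(tert-butyldimethylsilyl)oxy]-6,10,10-trimethyldodeca-1,5,11-trien-2-yl trifluoromethanesulfonate | C=CC(C)(C)[C@H](O[Si](C)(C)C(C)(C)C)CC/C(C)=C/CCC(=C)OS(=O)(=O)C(F)(F)F
A7 | alternative 3 | (5E,9R)-9-[(tert-butyldimethylsilyl)oxy]-6,10,10-trimethyldodeca-5,11-dien-2-one | C=CC(C)(C)[C@H](O[Si](C)(C)C(C)(C)C)CC/C(C)=C/CCC(C)=O
```
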